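**Plan**
Retrosynthesis: the 14-membered ring is cut at the enol ether C–O bond and at the ester of the primary alcohol, the 10-membered lactone at its ester, and the bridging tertiary ether at its allylic C–O bond and at the alkenyl–carbinol C–C bond.
The cyclohexene is then cut at its two opposite single bonds (ring-fusion CH to vinylic CH, and side-chain-bearing allylic CH to the oxygenated quaternary carbon), leaving a 2-oxabicyclo[2.2.2]oct-7-en-3-one and an (E)-allyl sulfone.
Enabling feature: in this bicycle the lactone carbonyl carbon and the alkene CH flank the same bridgehead CH, 1,3-syn on the side of the lactone bridge; the bridgehead cannot enolise and the ring oxygen on the other bridgehead cannot be β-eliminated, since either would need a bridgehead double bond.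
Forward: a pyranone Diels–Alder reaction gives the bicyclic lactone, a sulfone-relayed [3+3] annulation fuses the cyclohexene on, alkenyl addition and ionisation re-close the ether bridge, a Shiina lactonisation closes the 10-membered ring, and esterification plus gold-catalysed hydroalkoxylation close the 14-membered ring.
Stereochemistry: the bicycle from a removable (S)-arylethyl vinyl ether, the methoxy carbinol from (S)-glycidyl ether, the triol segment from (R)-glyceraldehyde acetonide and an Evans syn-aldol.
The cyclohexene stereocentres follow from the face and tether of the bicycle and the (E)-alkene; the ring carbinol comes from a late hydride reduction on the open face.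

Key step: step 7

Remark: the (S)-1-(4-methoxyphenyl)ethyl group is assumed to bias the cycloaddition of step 3 towards the diastereomer drawn as 5; if the bias is the other way, the (R)-alcohol is used in step 2 and nothing else changes.
Remark: 13 and 14 are drawn as bridged lactols; each can open to its δ-hydroxy ketone tautomer, which is the form that reacts in step 15; the sulfonyl-bearing sp3 carbon of 12 and 13 and the carbinol carbon of 27 are left undefined because they are removed or ionised later.

**Route**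

Step 1
Reactants: 1 5-bromo-2H-pyran-2-one
Product: 2 5-(phenylsulfonyl)-2H-pyran-2-one
Conditions: PhSO2Na, Pd2(dba)3 (2.5 mol%), Xantphos (5 mol%), Cs2CO3, n-Bu4NCl, toluene, 80 °C
Reagents that add atoms: sodium benzenesulfinate, [Na+].[O-]S(=O)c1ccccc1
Why: Palladium-catalysed sulfonylation of a vinyl bromide with a sulfinate salt is a known C–S cross-coupling, and the electron-poor bromopyranone should undergo oxidative addition readily.

Step 2
Reactants: 3 (S)-1-(4-methoxyphenyl)ethan-1-ol
Product: 4 1-methoxy-4-[(1S)-1-(vinyloxy)ethyl]benzene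
Conditions: butyl vinyl ether (solvent), Pd(OCOCF3)2 (1 mol%), 4,7-diphenyl-1,10-phenanthroline (1 mol%), Et3N, 75 °C
Reagents that add atoms: butyl vinyl ether, C=COCCCC
Why: Palladium-catalysed transfer vinylation (transetherification) of a secondary alcohol with an excess of an alkyl vinyl ether does not touch the carbinol stereocentre.

Step 3
Reactants: 2 5-(phenylsulfonyl)-2H-pyran-2-one; 4 1-methoxy-4-[(1S)-1-(vinyloxy)ethyl]benzene
Product: 5 (1S,4S,5S)-5-[(1S)-1-(4-methoxyphenyl)ethoxy]-7-(phenylsulfonyl)-2-oxabicyclo[2.2.2]oct-7-en-3-one (ether endo, syn to the alkene bridge)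
Conditions: CH2Cl2, 25 °C, 48 h; chromatography to remove the minor diastereomers
Reagents that add atoms: none
Why: In this inverse-electron-demand Diels–Alder reaction the unsubstituted enol ether carbon should bond to the ring carbon next to the ring oxygen (β to the sulfone), the alkoxy group should go endo, and the (S)-arylethyl group should select the diene face, so both bridgeheads and the ether carbon are set together.

Step 4
Reactants: 6 (S)-2-{[(4-methoxybenzyl)oxy]methyl}oxirane
Product: 7 (S)-1-[(4-methoxybenzyl)oxy]pent-4-en-2-ol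
Conditions: vinylmagnesium bromide, CuI (10 mol%), THF, −30 °C
Reagents that add atoms: vinylmagnesium bromide, C=C[Mg]Br
Why: Copper-catalysed SN2 opening of the terminal epoxide at its CH2 carbon leaves the stereocentre unchanged.

Step 5
Reactants: 7 (S)-1-[(4-methoxybenzyl)oxy]pent-4-en-2-ol
Product: 8 1-methoxy-4-({[(2S)-2-methoxypent-4-en-1-yl]oxy}methyl)benzene
Conditions: NaH, MeI, THF, 0 °C to 25 °C
Reagents that add atoms: iodomethane, CI
Why: Williamson O-methylation of the sodium alkoxide occurs at oxygen only and retains configuration.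

Step 6
Reactants: 8 1-methoxy-4-({[(2S)-2-methoxypent-4-en-1-yl]oxy}methyl)benzene; 9 allyl phenyl sulfone
Product: 10 1-methoxy-4-({[(2S,4E)-2-methoxy-6-(phenylsulfonyl)hex-4-en-1-yl]oxy}methyl)benzene
Conditions: 9 (3 equiv), second-generation Grubbs catalyst (5 mol%), CH2Cl2, 40 °C
Reagents that add atoms: none
Why: Olefin cross-metathesis of two terminal alkenes with loss of ethene should give the thermodynamically favoured (E)-allyl sulfone.

Step 7
Reactants: 10 1-methoxy-4-({[(2S,4E)-2-methoxy-6-(phenylsulfonyl)hex-4-en-1-yl]oxy}methyl)benzene; 5 (1S,4S,5S)-5-[(1S)-1-(4-methoxyphenyl)ethoxy]-7-(phenylsulfonyl)-2-oxabicyclo[2.2.2]oct-7-en-3-one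
Product: 13 tricyclic bis-sulfonyl lactol (cyclohexene fused to the oxabicycle), via lithiated sulfone 11 (not isolated), via lithiated Michael adduct 12 (not isolated)
Conditions: n-BuLi (1.05 equiv), THF/HMPA (10:1), −78 °C; then 5, −78 °C to −30 °C; AcOH, −78 °C
Reagents that add atoms: none
Why: Proposed new method: the lithiated allyl sulfone 11 should add through its sulfonyl-bearing carbon to the β-carbon of the strained vinyl sulfone of 5 from the face next to the flat lactone bridge (the other face carries the endo ether), the resulting alkyl α-sulfonyl carbanion should be quenched by the more acidic, doubly activated C–H of the adduct to give the allyl sulfonyl carbanion 12, and 12 should close through its γ-carbon onto the lactone carbonyl held 1,3-syn to it, the lithium alkoxide being protonated to lactol 13. The closest known reaction types are the conjugate addition of sulfonyl carbanions to vinyl sulfones and the acylation of sulfonyl carbanions by lactones, merged here into a Michael/Claisen-type [3+3] annulation in which the allyl sulfone serves as a propene 1,3-dianion. The cyclohexene closes by 6-exo-trig attack of the γ-terminus on C=O, because closure through the α-carbon would give a cyclobutane. The bicycle makes this possible: the lactone α-carbon is a bridgehead and cannot enolise, and the carbanion next to the oxygen-bearing bridgehead cannot expel that oxygen, so the lactone stays an electrophile and the cage stays intact. The ring-fusion CH is set by the facial bias of the bicycle, the hemiketal carbon by the tether, and the side-chain-bearing CH by the (E)-geometry of the allyl anion in a half-chair transition state with the chain pseudo-equatorial, which is also the epimer expected from protonation on the convex face or from equilibration through the hydroxy ketone. The selectivity needed is α-attack in the first and γ-attack in the second C–C bond formation, which HMPA (soft α-addition of the separated ion pair) and ring size should secure.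

Step 8
Reactants: 13 tricyclic bis-sulfonyl lactol
Product: 14 tricyclic lactol (both sulfonyl groups replaced by hydrogen)
Conditions: Na(Hg) (6% Na), Na2HPO4, MeOH/THF (2:1), −20 °C to 0 °C
Reagents that add atoms: none
Why: Reductive desulfonylation by electron transfer should cleave both C–S bonds, the vinyl sulfone giving the ring alkene in place and the alkyl sulfone the CH2 group, while β-elimination of the ring oxygen is again excluded by the bridgehead.

Step 9
Reactants: 16 3-[(tert-butyldiphenylsilyl)oxy]propanoic acid; 15 (S)-4-benzyl-1,3-oxazolidin-2-one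
Product: 18 (S)-4-benzyl-3-{3-[(tert-butyldiphenylsilyl)oxy]propanoyl}-1,3-oxazolidin-2-one, via mixed pivalic anhydride 17 (not isolated)
Conditions: PivCl, Et3N, THF, −20 °C; then 15, LiCl, 25 °C
Reagents that add atoms: none
Why: N-Acylation of the oxazolidinone by a mixed pivalic anhydride in the presence of LiCl is the standard route to an Evans imide.

Step 10
Reactants: 18 (S)-4-benzyl-3-{3-[(tert-butyldiphenylsilyl)oxy]propanoyl}-1,3-oxazolidin-2-one; 19 (R)-2,2-dimethyl-1,3-dioxolane-4-carbaldehyde
Product: 21 (2S,3S) syn-aldol adduct (α-silyloxymethyl, β-hydroxy, (R)-dioxolane), via dibutylboron (Z)-enolate 20 (not isolated)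
Conditions: Bu2BOTf, i-Pr2NEt, CH2Cl2, −78 °C to 0 °C; then 19, −78 °C to 0 °C; pH 7 buffer, MeOH
Reagents that add atoms: none
Why: In this Evans syn-aldol reaction the (Z)-boron enolate should react through a chair Zimmerman–Traxler transition state on the face away from the benzyl group, setting both new stereocentres under auxiliary control.

Step 11
Reactants: 21 (2S,3S) syn-aldol adduct
Product: 22 tert-butyldimethylsilyl ether of 21
Conditions: TBSOTf, 2,6-lutidine, CH2Cl2, −78 °C to 0 °C
Reagents that add atoms: tert-butyldimethylsilyl trifluoromethanesulfonate, CC(C)(C)[Si](C)(C)OS(=O)(=O)C(F)(F)F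
Why: Silylation of the secondary hydroxyl with a silyl triflate and a hindered base is a routine protection that does not affect the stereocentres.

Step 12
Reactants: 22 tert-butyldimethylsilyl ether of 21
Product: 23 primary alcohol (2-(silyloxymethyl)-3-silyloxy-3-dioxolanylpropan-1-ol)
Conditions: LiBH4, MeOH (1.1 equiv), THF, 0 °C
Reagents that add atoms: none
Why: Reductive cleavage of the N-acyl oxazolidinone by LiBH4 gives the primary alcohol and returns the auxiliary without epimerising the α-centre.

Step 13
Reactants: 23 primary alcohol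
Product: 24 α-branched aldehyde
Conditions: Dess–Martin periodinane, CH2Cl2, 0 °C to 25 °C; used crude
Reagents that add atoms: none
Why: Dess–Martin oxidation is mild and non-basic, so the α-stereocentre of the aldehyde should survive.

Step 14
Reactants: 24 α-branched aldehyde
Product: 25 (Z)-2-iodoalkene (iodine cis to the branched chain)
Conditions: EtPPh3I, n-BuLi, THF, 25 °C; I2, −78 °C; NaHMDS, −20 °C; then 24, THF/HMPA, −78 °C
Reagents that add atoms: ethyltriphenylphosphonium iodide, CC[P+](c1ccccc1)(c1ccccc1)c1ccccc1.[I-]; iodine, II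
Why: In the Stork–Zhao olefination the α-iodo ylide should give the (Z)-iodoalkene under kinetic control at low temperature.

Step 15
Reactants: 25 (Z)-2-iodoalkene; 14 tricyclic lactol
Product: 27 diol (tertiary allylic carbinol and secondary ring hydroxyl), via alkenyllithium 26 (not isolated)
Conditions: 25 (2.5 equiv), t-BuLi (5.0 equiv), Et2O, −78 °C; CeCl3, THF, −78 °C; then 14, −78 °C to −40 °C
Reagents that add atoms: none
Why: Iodine–lithium exchange retains the alkene geometry, and the derived organocerium should add 1,2 to the ketone tautomer of the lactol rather than enolise it, the configuration of the new carbinol being irrelevant because it is ionised in step 16.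

Step 16
Reactants: 27 diol
Product: 28 bridged tertiary ether (2-oxabicyclo[2.2.2]octane fused to the cyclohexene, alkenyl group on the quaternary carbon)
Conditions: PPTS (10 mol%), 4 Å molecular sieves, CH2Cl2, 0 °C to 25 °C
Reagents that add atoms: none
Why: In this acid-catalysed SN1 etherification the tertiary allylic alcohol ionises and the cis-disposed ring hydroxyl captures the cation in a 6-exo closure, and the ether carbon can form only in the configuration that keeps bridge, ring fusion and cyclohexene mutually cis.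

Step 17
Reactants: 28 bridged tertiary ether
Product: 29 diol (primary alcohol and ring secondary alcohol freed)
Conditions: DDQ (3 equiv), CH2Cl2/pH 7 phosphate buffer (10:1), 0 °C to 25 °C
Reagents that add atoms: none
Why: Oxidative cleavage by DDQ removes both the 4-methoxybenzyl and the 1-(4-methoxyphenyl)ethyl ether while leaving silyl ethers and the acetonide in place.

Step 18
Reactants: 29 diol
Product: 30 keto aldehyde (ring ketone and α-methoxy aldehyde)
Conditions: Dess–Martin periodinane (3 equiv), CH2Cl2, 0 °C to 25 °C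
Reagents that add atoms: none
Why: Dess–Martin oxidation converts the primary alcohol into the aldehyde and the wrongly configured ring carbinol into the ketone in one operation, and the ketone cannot eliminate the bridge oxygen because that would need a bridgehead alkene.

Step 19
Reactants: 30 keto aldehyde
Product: 31 keto acid
Conditions: NaClO2, NaH2PO4, 2-methylbut-2-ene, t-BuOH/H2O, 0 °C to 25 °C
Reagents that add atoms: sodium chlorite, [Na+].[O-]Cl=O
Why: Pinnick oxidation converts the aldehyde into the acid without epimerising the α-methoxy centre, with the alkene scavenger protecting the other double bonds.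

Step 20
Reactants: 31 keto acid
Product: 32 hydroxy keto acid (seco acid)
Conditions: HF·pyridine, pyridine, THF, 0 °C to 25 °C
Reagents that add atoms: none
Why: Buffered HF·pyridine should remove the secondary tert-butyldimethylsilyl ether while the primary tert-butyldiphenylsilyl ether and the acetonide persist.

Step 21
Reactants: 32 hydroxy keto acid (seco acid)
Product: 33 ten-membered keto lactone
Conditions: 2-methyl-6-nitrobenzoic anhydride, DMAP, CH2Cl2 (1 mM), 25 °C, slow addition
Reagents that add atoms: none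
Why: Shiina macrolactonisation at room temperature and high dilution should close the ten-membered ring, which is pre-organised by the (Z)-alkene and the rigid tricycle, without epimerising the α-methoxy acid.

Step 22
Reactants: 33 ten-membered keto lactone
Product: 34 hydroxy lactone (ring carbinol syn to the ether bridge)
Conditions: NaBH4, MeOH/CH2Cl2 (1:1), −40 °C
Reagents that add atoms: none
Why: Hydride should attack the ketone from the open face next to the CH2–CH bridge, because the other face is shielded by the alkenyl group, placing the hydroxyl on the side of the ether bridge while the lactone survives at low temperature.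

Step 23
Reactants: 34 hydroxy lactone
Product: 35 diol lactone (primary hydroxyl freed)
Conditions: TBAF, AcOH (1:1), THF, 0 °C to 25 °C
Reagents that add atoms: none
Why: Buffered fluoride cleaves the primary tert-butyldiphenylsilyl ether without opening the lactone or the acetonide.

Step 24
Reactants: 36 3,4-dibromo-1H-pyrrole-2,5-dione
Product: 37 tert-butyl 3-(4-bromo-2,5-dioxo-2,5-dihydro-1H-pyrrol-3-yl)propanoate
Conditions: (3-tert-butoxy-3-oxopropyl)zinc bromide (2.2 equiv), Pd2(dba)3 (2.5 mol%), P(2-furyl)3 (10 mol%), THF, 0 °C to 25 °C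
Reagents that add atoms: (3-tert-butoxy-3-oxopropyl)zinc bromide, CC(C)(C)OC(=O)CC[Zn]Br
Why: Negishi coupling of the ester homoenolate should stop after one substitution, because the first alkyl group deactivates the remaining C–Br bond.

Step 25
Reactants: 37 tert-butyl 3-(4-bromo-2,5-dioxo-2,5-dihydro-1H-pyrrol-3-yl)propanoate
Product: 38 tert-butyl 3-{2,5-dioxo-4-[(trimethylsilyl)ethynyl]-2,5-dihydro-1H-pyrrol-3-yl}propanoate
Conditions: tributyl[(trimethylsilyl)ethynyl]stannane (1.2 equiv), Pd(PPh3)4 (5 mol%), toluene, 60 °C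
Reagents that add atoms: tributyl[(trimethylsilyl)ethynyl]stannane, CCCC[Sn](CCCC)(CCCC)C#C[Si](C)(C)C
Why: Stille coupling installs the alkyne under neutral, amine-free conditions, which avoids addition–elimination of amines on the bromomaleimide.

Step 26
Reactants: 38 tert-butyl 3-{2,5-dioxo-4-[(trimethylsilyl)ethynyl]-2,5-dihydro-1H-pyrrol-3-yl}propanoate
Product: 39 3-{2,5-dioxo-4-[(trimethylsilyl)ethynyl]-2,5-dihydro-1H-pyrrol-3-yl}propanoic acid
Conditions: TFA/CH2Cl2 (1:4), 0 °C to 25 °C
Reagents that add atoms: none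
Why: Acidolysis of the tert-butyl ester frees the acid without base, which the imide would not tolerate.

Step 27
Reactants: 35 diol lactone; 39 3-{2,5-dioxo-4-[(trimethylsilyl)ethynyl]-2,5-dihydro-1H-pyrrol-3-yl}propanoic acid
Product: 40 primary ester of 35 with 39
Conditions: EDC·HCl, DMAP (0.1 equiv), CH2Cl2, 0 °C
Reagents that add atoms: none
Why: Carbodiimide esterification should acylate the primary hydroxyl in preference to the hindered ring carbinol, and the silyl cap keeps nucleophiles off the alkyne terminus.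

Step 28
Reactants: 40 primary ester
Product: 41 triol (acetonide removed, silyl alkyne intact)
Conditions: AcOH/H2O (4:1), 40 °C
Reagents that add atoms: none
Why: Mild aqueous acid hydrolyses the terminal acetonide and leaves esters, imide and the bridged ether untouched.

Step 29
Reactants: 41 triol
Product: 42 terminal alkyne triol
Conditions: AgOTf (10 mol%), CH2Cl2/MeOH/H2O (7:4:1), 25 °C
Reagents that add atoms: none
Why: Silver-catalysed protodesilylation removes the alkynyl trimethylsilyl group under neutral conditions that spare the imide and the lactones.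

Step 30
Reactants: 42 terminal alkyne triol
Product: 43 CNP0072183.2 (target)
Conditions: AuCl(PPh3) (10 mol%), AgOTf (10 mol%), 2,6-di-tert-butylpyridine (20 mol%), toluene (0.5 mM), 25 °C
Reagents that add atoms: none
Why: Proposed new method: π-activation of the terminal ynimide by cationic monovalent gold should let the primary hydroxyl add to the terminal (β) carbon anti to the metal in a 14-endo-dig closure, and protodeauration with retention should then give the (Z)-enol ether, the closest known reaction being the gold-catalysed anti-hydroalkoxylation of propiolates and other electron-poor alkynes.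

**Compound list**
1 | 5-bromo-2H-pyran-2-one | O=C1C=CC(Br)=CO1 | starting material
2 | 5-(phenylsulfonyl)-2H-pyran-2-one | O=C1C=CC(=CO1)S(=O)(=O)c1ccccc1 | intermediate
3 | (S)-1-(4-methoxyphenyl)ethan-1-ol | C[C@H](O)c1ccc(OC)cc1 | starting material
4 | 1-methoxy-4-[(1S)-1-(vinyloxy)ethyl]benzene | C=CO[C@@H](C)c1ccc(OC)cc1 | intermediate
5 | (1S,4S,5S)-5-[(1S)-1-(4-methoxyphenyl)ethoxy]-7-(phenylsulfonyl)-2-oxabicyclo[2.2.2]oct-7-en-3-one | O=C1O[C@H]2C[C@H](O[C@@H](C)c3ccc(OC)cc3)[C@@H]1C=C2S(=O)(=O)c1ccccc1 | intermediate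
6 | (S)-2-{[(4-methoxybenzyl)oxy]methyl}oxirane | COc1ccc(COC[C@@H]2CO2)cc1 | starting material
7 | (S)-1-[(4-methoxybenzyl)oxy]pent-4-en-2-ol | COc1ccc(COC[C@@H](O)CC=C)cc1 | intermediate
8 | 1-methoxy-4-({[(2S)-2-methoxypent-4-en-1-yl]oxy}methyl)benzene | COc1ccc(COC[C@@H](OC)CC=C)cc1 | intermediate
9 | allyl phenyl sulfone | C=CCS(=O)(=O)c1ccccc1 | starting material
10 | 1-methoxy-4-({[(2S,4E)-2-methoxy-6-(phenylsulfonyl)hex-4-en-1-yl]oxy}methyl)benzene | COc1ccc(COC[C@@H](OC)C/C=C/CS(=O)(=O)c2ccccc2)cc1 | intermediate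
11 | lithiated sulfone (α-sulfonyl allyl anion of 10) | COc1ccc(COC[C@@H](OC)C/C=C/[CH-]S(=O)(=O)c2ccccc2)cc1.[Li+] | intermediate
12 | lithiated Michael adduct (bicyclic lactone with ring alkyl sulfone and side-chain allyl sulfonyl carbanion) | O=C1O[C@H]2C[C@H](O[C@@H](C)c3ccc(OC)cc3)[C@@H]1[C@H](C2S(=O)(=O)c1ccccc1)[C-](/C=C/C[C@H](OC)COCc1ccc(OC)cc1)S(=O)(=O)c1ccccc1.[Li+] | intermediate
13 | tricyclic bis-sulfonyl lactol | CO[C@H](COCc1ccc(OC)cc1)C[C@H]1C=C(S(=O)(=O)c2ccccc2)[C@H]2C(S(=O)(=O)c3ccccc3)[C@@H]3C[C@H](O[C@@H](C)c4ccc(OC)cc4)[C@H]2[C@]1(O3)O | intermediate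
14 | tricyclic lactol | CO[C@H](COCc1ccc(OC)cc1)C[C@H]1C=C[C@H]2C[C@@H]3C[C@H](O[C@@H](C)c4ccc(OC)cc4)[C@H]2[C@]1(O3)O | intermediate
15 | (S)-4-benzyl-1,3-oxazolidin-2-one | O=C1N[C@@H](Cc2ccccc2)CO1 | starting material
16 | 3-[(tert-butyldiphenylsilyl)oxy]propanoic acid | OC(=O)CCO[Si](c1ccccc1)(c1ccccc1)C(C)(C)C | starting material
17 | mixed pivalic anhydride of 16 | CC(C)(C)C(=O)OC(=O)CCO[Si](c1ccccc1)(c1ccccc1)C(C)(C)C | intermediate
18 | (S)-4-benzyl-3-{3-[(tert-butyldiphenylsilyl)oxy]propanoyl}-1,3-oxazolidin-2-one | O=C(CCO[Si](c1ccccc1)(c1ccccc1)C(C)(C)C)N1[C@@H](Cc2ccccc2)COC1=O | intermediate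
19 | (R)-2,2-dimethyl-1,3-dioxolane-4-carbaldehyde | O=C[C@H]1COC(C)(C)O1 | starting material
20 | dibutylboron (Z)-enolate of 18 | CCCCB(CCCC)O/C(=C\CO[Si](c1ccccc1)(c1ccccc1)C(C)(C)C)N1[C@@H](Cc2ccccc2)COC1=O | intermediate
21 | (2S,3S) syn-aldol adduct | O=C([C@@H](CO[Si](c1ccccc1)(c1ccccc1)C(C)(C)C)[C@H](O)[C@H]1COC(C)(C)O1)N1[C@@H](Cc2ccccc2)COC1=O | intermediate
22 | tert-butyldimethylsilyl ether of 21 | O=C([C@@H](CO[Si](c1ccccc1)(c1ccccc1)C(C)(C)C)[C@H](O[Si](C)(C)C(C)(C)C)[C@H]1COC(C)(C)O1)N1[C@@H](Cc2ccccc2)COC1=O | intermediate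
23 | primary alcohol | OC[C@@H](CO[Si](c1ccccc1)(c1ccccc1)C(C)(C)C)[C@H](O[Si](C)(C)C(C)(C)C)[C@H]1COC(C)(C)O1 | intermediate
24 | α-branched aldehyde | O=C[C@@H](CO[Si](c1ccccc1)(c1ccccc1)C(C)(C)C)[C@H](O[Si](C)(C)C(C)(C)C)[C@H]1COC(C)(C)O1 | intermediate
25 | (Z)-2-iodoalkene | I/C(C)=C\[C@@H](CO[Si](c1ccccc1)(c1ccccc1)C(C)(C)C)[C@H](O[Si](C)(C)C(C)(C)C)[C@H]1COC(C)(C)O1 | intermediate
26 | alkenyllithium from 25 | [Li]/C(C)=C\[C@@H](CO[Si](c1ccccc1)(c1ccccc1)C(C)(C)C)[C@H](O[Si](C)(C)C(C)(C)C)[C@H]1COC(C)(C)O1 | intermediate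
27 | diol (tertiary allylic carbinol, secondary ring hydroxyl) | CO[C@H](COCc1ccc(OC)cc1)C[C@H]1C=C[C@H]2C[C@@H](O)C[C@H](O[C@@H](C)c3ccc(OC)cc3)[C@H]2C1(O)/C(C)=C\[C@@H](CO[Si](c1ccccc1)(c1ccccc1)C(C)(C)C)[C@H](O[Si](C)(C)C(C)(C)C)[C@H]1COC(C)(C)O1 | intermediate
28 | bridged tertiary ether | CO[C@H](COCc1ccc(OC)cc1)C[C@H]1C=C[C@H]2C[C@@H]3C[C@H](O[C@@H](C)c4ccc(OC)cc4)[C@H]2[C@]1(O3)/C(C)=C\[C@@H](CO[Si](c1ccccc1)(c1ccccc1)C(C)(C)C)[C@H](O[Si](C)(C)C(C)(C)C)[C@H]1COC(C)(C)O1 | intermediate
29 | diol (primary and ring secondary alcohol) | CO[C@H](CO)C[C@H]1C=C[C@H]2C[C@@H]3C[C@H](O)[C@H]2[C@]1(O3)/C(C)=C\[C@@H](CO[Si](c1ccccc1)(c1ccccc1)C(C)(C)C)[C@H](O[Si](C)(C)C(C)(C)C)[C@H]1COC(C)(C)O1 | intermediate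
30 | keto aldehyde | CO[C@H](C=O)C[C@H]1C=C[C@H]2C[C@@H]3CC(=O)[C@H]2[C@]1(O3)/C(C)=C\[C@@H](CO[Si](c1ccccc1)(c1ccccc1)C(C)(C)C)[C@H](O[Si](C)(C)C(C)(C)C)[C@H]1COC(C)(C)O1 | intermediate
31 | keto acid | CO[C@H](C(O)=O)C[C@H]1C=C[C@H]2C[C@@H]3CC(=O)[C@H]2[C@]1(O3)/C(C)=C\[C@@H](CO[Si](c1ccccc1)(c1ccccc1)C(C)(C)C)[C@H](O[Si](C)(C)C(C)(C)C)[C@H]1COC(C)(C)O1 | intermediate
32 | hydroxy keto acid (seco acid) | CO[C@H](C(O)=O)C[C@H]1C=C[C@H]2C[C@@H]3CC(=O)[C@H]2[C@]1(O3)/C(C)=C\[C@@H](CO[Si](c1ccccc1)(c1ccccc1)C(C)(C)C)[C@H](O)[C@H]1COC(C)(C)O1 | intermediate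
33 | ten-membered keto lactone | CO[C@H]1C[C@H]2C=C[C@H]3C[C@@H]4CC(=O)[C@H]3[C@]2(O4)/C(C)=C\[C@@H](CO[Si](c5ccccc5)(c5ccccc5)C(C)(C)C)[C@H](OC1=O)[C@H]5COC(C)(C)O5 | intermediate
34 | hydroxy lactone | CO[C@H]1C[C@H]2C=C[C@H]3C[C@@H]4C[C@@H](O)[C@H]3[C@]2(O4)/C(C)=C\[C@@H](CO[Si](c5ccccc5)(c5ccccc5)C(C)(C)C)[C@H](OC1=O)[C@H]5COC(C)(C)O5 | intermediate
35 | diol lactone | CO[C@H]1C[C@H]2C=C[C@H]3C[C@@H]4C[C@@H](O)[C@H]3[C@]2(O4)/C(C)=C\[C@@H](CO)[C@H](OC1=O)[C@H]5COC(C)(C)O5 | intermediate
36 | 3,4-dibromo-1H-pyrrole-2,5-dione | O=C1NC(=O)C(Br)=C1Br | starting material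
37 | tert-butyl 3-(4-bromo-2,5-dioxo-2,5-dihydro-1H-pyrrol-3-yl)propanoate | CC(C)(C)OC(=O)CCC1=C(Br)C(=O)NC1=O | intermediate
38 | tert-butyl 3-{2,5-dioxo-4-[(trimethylsilyl)ethynyl]-2,5-dihydro-1H-pyrrol-3-yl}propanoate | CC(C)(C)OC(=O)CCC1=C(C#C[Si](C)(C)C)C(=O)NC1=O | intermediate
39 | 3-{2,5-dioxo-4-[(trimethylsilyl)ethynyl]-2,5-dihydro-1H-pyrrol-3-yl}propanoic acid | OC(=O)CCC1=C(C#C[Si](C)(C)C)C(=O)NC1=O | intermediate
40 | primary ester of 35 with 39 | CO[C@H]1C[C@H]2C=C[C@H]3C[C@@H]4C[C@@H](O)[C@H]3[C@]2(O4)/C(C)=C\[C@@H](COC(=O)CCC5=C(C#C[Si](C)(C)C)C(=O)NC5=O)[C@H](OC1=O)[C@H]5COC(C)(C)O5 | intermediate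
41 | triol with silyl alkyne | CO[C@H]1C[C@H]2C=C[C@H]3C[C@@H]4C[C@@H](O)[C@H]3[C@]2(O4)/C(C)=C\[C@@H](COC(=O)CCC5=C(C#C[Si](C)(C)C)C(=O)NC5=O)[C@H](OC1=O)[C@H](O)CO | intermediate
42 | terminal alkyne triol | CO[C@H]1C[C@H]2C=C[C@H]3C[C@@H]4C[C@@H](O)[C@H]3[C@]2(O4)/C(C)=C\[C@@H](COC(=O)CCC5=C(C#C)C(=O)NC5=O)[C@H](OC1=O)[C@H](O)CO | intermediate
43 | CNP0072183.2 | CO[C@H]1C[C@H]2C=C[C@H]3C[C@@H]4C[C@@H](O)[C@H]3[C@]2(O4)/C(C)=C\[C@H]2COC(=O)CCC3=C(/C=C\OC[C@@H](O)[C@H]2OC1=O)C(=O)NC3=O | target

**Step count and risks**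
Total step count: 30. Longest linear sequence: 19 steps (from 16 through steps 9–23 and 27–30).

Most likely to fail:

1. Step 7 (Proposed new method). The second C–C bond formation may not occur (the allyl sulfonyl carbanion may stop at the Michael stage or undergo retro-Michael), and the tetrahedral intermediate may open and enolise so that the side-chain-bearing centre is set by protonation and not by ring closure. The fallback sets out from 5 and 8 and returns at 14, using known reactions only. Cross-metathesis of 8 with allyl bromide gives the (E)-allylic bromide F1. Copper-mediated conjugate addition of vinylmagnesium bromide to the vinyl sulfone of 5, from the lactone face, gives the vinyl adduct F2. Zinc-mediated Barbier allylation of the lactone carbonyl of F2 with F1 (γ-attack) gives the lactol F3. Ring-closing metathesis of its two vinyl groups then forms the cyclohexene F4, whose remaining sulfonyl group is removed with Na(Hg) to give 14. In this fallback the side-chain-bearing centre is not controlled and the epimers must be separated.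

2. Step 30 (Proposed new method). Addition may be slow, may proceed twice (ketal formation), or may be followed by isomerisation of the (Z)-enol ether. The fallback sets out from 42 and returns at 43. Hydroiodination of the ynimide with NaI/AcOH (anti-addition) gives the (Z)-2-iodovinyl maleimide F5. Intramolecular copper-catalysed C–O coupling of the primary hydroxyl with the vinyl iodide (CuI, 3,4,7,8-tetramethyl-1,10-phenanthroline, Cs2CO3, toluene, high dilution) then closes the ring with retention of geometry.

3. Step 15. Enolisation or double-bond migration of the β,γ-unsaturated ketone tautomer may compete with addition, and the lactol hydroxyl consumes the advanced organometallic. The fallback sets out from 14 and returns at 28. Silylation (TESCl, imidazole, DMF) traps the open tautomer as the triethylsilyl ether ketone F6. Addition of 26 (1.3 equiv, LaCl3·2LiCl) gives the tertiary alcohol F7. PPTS in wet CH2Cl2 then removes the silyl group and closes the ether bridge to 28.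

**Further compounds**
F1 | step 7 | 1-({[(2S,4E)-6-bromo-2-methoxyhex-4-en-1-yl]oxy}methyl)-4-methoxybenzene | COc1ccc(COC[C@@H](OC)C/C=C/CBr)cc1
F2 | step 7 | vinyl adduct of 5 (8-vinyl-7-(phenylsulfonyl)-2-oxabicyclo[2.2.2]octan-3-one) | O=C1O[C@H]2C[C@H](O[C@@H](C)c3ccc(OC)cc3)[C@@H]1[C@@H](C=C)C2S(=O)(=O)c1ccccc1
F3 | step 7 | bicyclic lactol carrying two vinyl groups | COc1ccc(COC[C@@H](OC)CC(C=C)C2(O)O[C@H]3C[C@H](O[C@@H](C)c4ccc(OC)cc4)[C@@H]2[C@@H](C=C)C3S(=O)(=O)c2ccccc2)cc1
F4 | step 7 | tricyclic mono-sulfonyl lactol | CO[C@H](COCc1ccc(OC)cc1)C[C@H]1C=C[C@H]2C(S(=O)(=O)c3ccccc3)[C@@H]3C[C@H](O[C@@H](C)c4ccc(OC)cc4)[C@H]2[C@]1(O3)O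
F5 | step 30 | (Z)-2-iodovinyl maleimide triol | CO[C@H]1C[C@H]2C=C[C@H]3C[C@@H]4C[C@@H](O)[C@H]3[C@]2(O4)/C(C)=C\[C@@H](COC(=O)CCC5=C(/C=C\I)C(=O)NC5=O)[C@H](OC1=O)[C@H](O)CO
F6 | step 15 | triethylsilyl ether of the hydroxy ketone tautomer of 14 | CO[C@H](COCc1ccc(OC)cc1)C[C@H]1C=C[C@H]2C[C@@H](O[Si](CC)(CC)CC)C[C@H](O[C@@H](C)c3ccc(OC)cc3)[C@H]2C1=O
F7 | step 15 | tertiary alcohol triethylsilyl ether | CO[C@H](COCc1ccc(OC)cc1)C[C@H]1C=C[C@H]2C[C@@H](O[Si](CC)(CC)CC)C[C@H](O[C@@H](C)c3ccc(OC)cc3)[C@H]2C1(O)/C(C)=C\[C@@H](CO[Si](c1ccccc1)(c1ccccc1)C(C)(C)C)[C@H](O[Si](C)(C)C(C)(C)C)[C@H]1COC(C)(C)O1
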